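**Strategy**

1. Cuts: the two isovalerate C–O bonds and the aldehyde oxidation level are adjusted last. The core is then tied as a lactone (C3–O to the formyl carbon), and this lactone is cut at O1–C2, at the bond between the methylene-bearing carbon and the carbonyl carbon (that carbon is CO) and at the lactone C–O bond. The C3–alkyne bond and the aryl–CHO bond are the earlier cuts.
2. Enabling feature: the C3 oxygen, C3, C2, the methylene-bearing carbon and the formyl carbon are five atoms in a row on one face of the dihydrofuran ring (2,3-cis). They are therefore a masked cis-fused α-methylene-γ-butyrolactone (ring C) on the dihydrofuran ring B, and both rings can come from an ortho-hydroxyaryl buta-2,3-dienyl carbinol and CO.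
3. Forward order: the benzene ring A is bought; formylation, alkynylation and allene homologation build the chain; one operation closes ring B (O1–C2) and then ring C (CO insertion, lactonisation); ring C is reduced open again, which leaves the dihydrobenzofuran; acylation and oxidation finish.
4. Stereochemistry: C3 comes from a catalyst-controlled alkynylation of the aldehyde; C2 is set relative to C3 by the lactone tether in the key step; the side-chain (R)-carbinol comes from an (R,R)-TsDPEN ruthenium transfer hydrogenation.

Key step: step 7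

Assumption: the ProPhenol antipode that gives Si-face alkynyl transfer in step 3 is to be fixed by a Mosher ester analysis of 7 on the first run; both antipodes are commercial, so either outcome leaves the route unchanged.

**Route**

Step 1
Reactants: 1 4'-hydroxyacetophenone; 2 formaldehyde (used as paraformaldehyde)
Product: 4 5-acetyl-2-hydroxybenzaldehyde, via ortho-hydroxymethyl phenol 3 (not isolated)
Conditions: MgCl2 (1.5 equiv), Et3N (3.75 equiv), (CH2O)n (6.75 equiv), MeCN, reflux; then 1 M HCl
Reagents that add atoms: none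
Why: Magnesium-mediated ortho-formylation of a phenol (Casnati–Skattebøl reaction): the magnesium phenoxide delivers formaldehyde to the only free ortho position, the para position being blocked by the acetyl group, and a second formaldehyde takes up hydride from the hydroxymethyl intermediate 3 to give the salicylaldehyde.

Step 2
Reactants: 4 5-acetyl-2-hydroxybenzaldehyde
Product: 5 5-acetyl-2-[(4-methoxybenzyl)oxy]benzaldehyde
Conditions: PMBCl (1.2 equiv), K2CO3 (1.5 equiv), DMF, 50 °C
Reagents that add atoms: 4-methoxybenzyl chloride COc1ccc(CCl)cc1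
Why: Williamson ether synthesis on the acidic, hydrogen-bonded phenol; the PMB ether withstands Me2Zn, carbonate and the hot amine/copper medium of step 5 and can later be taken off oxidatively without acid.

Step 3
Reactants: 5 5-acetyl-2-[(4-methoxybenzyl)oxy]benzaldehyde; 6 trimethylsilylacetylene
Product: 7 1-{3-[(1R)-1-hydroxy-3-(trimethylsilyl)prop-2-yn-1-yl]-4-[(4-methoxybenzyl)oxy]phenyl}ethanone
Conditions: 6 (3 equiv), Me2Zn (3 equiv), ProPhenol (20 mol%, antipode for Si-face addition), Ph3P=O (40 mol%), toluene, 4 °C; aq. NH4Cl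
Reagents that add atoms: none
Why: Dinuclear zinc–ProPhenol catalysed asymmetric alkynylation of an aryl aldehyde: the in-situ alkynylzinc is transferred within the chiral bimetallic pocket to the Si face of the aldehyde, which sets the future C3 (descriptor R here because the silylalkynyl group outranks the aryl group), while the far less electrophilic aryl methyl ketone is left alone when the alkynylzinc is preformed and the aldehyde is added slowly.

Step 4
Reactants: 7 1-{3-[(1R)-1-hydroxy-3-(trimethylsilyl)prop-2-yn-1-yl]-4-[(4-methoxybenzyl)oxy]phenyl}ethanone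
Product: 8 1-{3-[(1S)-1-hydroxyprop-2-yn-1-yl]-4-[(4-methoxybenzyl)oxy]phenyl}ethanone
Conditions: K2CO3 (0.2 equiv), MeOH, 0 °C to rt
Reagents that add atoms: none
Why: Base-catalysed methanolysis of the alkynyl C–Si bond (protodesilylation); the carbinol centre is not involved and only its descriptor changes, to S, because the ethynyl group now ranks below the aryl group.

Step 5
Reactants: 8 1-{3-[(1S)-1-hydroxyprop-2-yn-1-yl]-4-[(4-methoxybenzyl)oxy]phenyl}ethanone; 2 formaldehyde (used as paraformaldehyde)
Product: 10 1-{3-[(1S)-1-hydroxybuta-2,3-dien-1-yl]-4-[(4-methoxybenzyl)oxy]phenyl}ethanone, via propargylic Mannich base 9 (not isolated)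
Conditions: (CH2O)n (2.5 equiv), Cy2NH (1.8 equiv), copper monoiodide (0.5 equiv), 1,4-dioxane, reflux
Reagents that add atoms: none
Why: Crabbé homologation in its dicyclohexylamine variant: copper-catalysed Mannich coupling of alkyne, formaldehyde and amine gives propargylic amine 9, which transfers hydride from an amine α-carbon to the alkyne and loses the imine to give the terminal allene; unprotected secondary propargylic alcohols are known to go through without loss of configuration, and the phenol is kept as its PMB ether so that no phenolic Mannich reaction can compete.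

Step 6
Reactants: 10 1-{3-[(1S)-1-hydroxybuta-2,3-dien-1-yl]-4-[(4-methoxybenzyl)oxy]phenyl}ethanone
Product: 11 1-{4-hydroxy-3-[(1S)-1-hydroxybuta-2,3-dien-1-yl]phenyl}ethanone
Conditions: DDQ (1.3 equiv), CH2Cl2/pH 7 phosphate buffer (10:1), 0 °C to rt
Reagents that add atoms: none
Why: Oxidative PMB cleavage by DDQ (hydride abstraction from the anisyl methylene, hydrolysis of the oxocarbenium ion); the acetyl-deactivated aryl ring, the allene and the carbinol are much harder to oxidise, and the neutral buffer spares the acid-sensitive allenyl carbinol.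

Step 7
Reactants: 11 1-{4-hydroxy-3-[(1S)-1-hydroxybuta-2,3-dien-1-yl]phenyl}ethanone; 12 carbon monoxide
Product: 15 (3aR,8bR)-7-acetyl-3-methylidene-3a,8b-dihydrofuro[3,2-b][1]benzofuran-2(3H)-one, via vinylpalladium chloride 13 (not isolated), via acylpalladium chloride 14 (not isolated)
Conditions: PdCl2(MeCN)2 (10 mol%), CuCl2 (3 equiv), NaOAc (4 equiv), CO (1 atm), THF (no alcohol), rt
Reagents that add atoms: none
Why: Proposed new method: PdCl2 binds the proximal double bond of the allene in 11, the phenoxide formed under NaOAc attacks the proximal allene carbon anti to palladium and closes the dihydrofuran ring (5-exo-trig, O1–C2 bond) to give the σ-vinylpalladium 13, CO inserts to the acylpalladium 14, and the C3 hydroxyl attacks the acyl carbon and closes the γ-lactone (5-exo-trig acyl substitution), the zerovalent palladium released being reoxidised by CuCl2. The closest known reaction types are the oxypalladation–alkoxycarbonylation of allenyl alcohols to 2-(oxacycloalkyl)acrylates under PdCl2/CuCl2/CO and the oxycarbonylative bicyclisation of 4-ene-1,3-diols to cis-fused bicyclic γ-lactones with the same catalyst system; an allene attacked by a phenol whose acylpalladium is trapped by an internal hydroxyl has not been described. C2 is the only new stereocentre and is set relative to the C3 carbinol from step 3: binding of the C3 hydroxyl to palladium places the metal on the allene face from which anti attack gives the 2,3-cis vinylpalladium, and because no external alcohol is present only the cis acylpalladium can lactonise, a trans-fused 5,5-bicycle being out of reach. A trans vinylpalladium, should it form, has no productive exit and is expected to revert by loss of the good para-acetylphenoxide leaving group, so the cascade should funnel through the cis series. The step needs attack of the phenol at the proximal allene carbon and not 5-endo attack of the C3 hydroxyl at the allene terminus (2,5-dihydrofuran formation); the para-acetyl group makes the phenol the only hydroxyl ionised by acetate, and it also holds back ionisation of the benzylic C3–O bond and ortho-quinone methide formation.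

Step 8
Reactants: 15 (3aR,8bR)-7-acetyl-3-methylidene-3a,8b-dihydrofuro[3,2-b][1]benzofuran-2(3H)-one
Product: 16 (3aR,8bR)-7-[(1R)-1-hydroxyethyl]-3-methylidene-3a,8b-dihydrofuro[3,2-b][1]benzofuran-2(3H)-one
Conditions: RuCl(p-cymene)[(R,R)-TsDPEN] (2 mol%), HCO2H/Et3N (5:2), CH2Cl2, 0 °C to rt
Reagents that add atoms: none
Why: Noyori–Ikariya asymmetric transfer hydrogenation of an aryl methyl ketone: the (R,R)-TsDPEN ruthenium hydride delivers hydrogen through the six-membered outer-sphere transition state to the face that gives the (R)-1-arylethanol, under catalyst control and independent of the distant ring stereocentres, and this polar hydride is selective for C=O over the unsaturated lactone.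

Step 9
Reactants: 16 (3aR,8bR)-7-[(1R)-1-hydroxyethyl]-3-methylidene-3a,8b-dihydrofuro[3,2-b][1]benzofuran-2(3H)-one
Product: 18 (2R,3R)-5-[(1R)-1-hydroxyethyl]-2-(3-hydroxyprop-1-en-2-yl)-2,3-dihydro-1-benzofuran-3-ol, via lactol 17 (not isolated)
Conditions: DIBAL-H (i-Bu2AlH, 5 equiv), CH2Cl2, −78 to 0 °C; aq. potassium sodium tartrate
Reagents that add atoms: none
Why: DIBAL-H reduction of an α-methylene-γ-lactone to the 2-methylene-1,4-diol in a non-coordinating solvent (1,2-addition, lactol 17, ring opening, second 1,2-addition), which removes the tether and frees the C3 hydroxyl and the primary allylic alcohol without touching a stereocentre.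

Step 10
Reactants: 18 (2R,3R)-5-[(1R)-1-hydroxyethyl]-2-(3-hydroxyprop-1-en-2-yl)-2,3-dihydro-1-benzofuran-3-ol
Product: 19 (2R,3R)-2-{3-[(tert-butyldimethylsilyl)oxy]prop-1-en-2-yl}-5-[(1R)-1-hydroxyethyl]-2,3-dihydro-1-benzofuran-3-ol
Conditions: TBSCl (1.05 equiv), imidazole (2 equiv), CH2Cl2, −20 to 0 °C
Reagents that add atoms: tert-butyldimethylsilyl chloride CC(C)(C)[Si](C)(C)Cl
Why: Sterically controlled silylation: the unhindered primary allylic hydroxyl reacts with TBSCl/imidazole far faster than the two secondary benzylic hydroxyls at low temperature.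

Step 11
Reactants: 19 (2R,3R)-2-{3-[(tert-butyldimethylsilyl)oxy]prop-1-en-2-yl}-5-[(1R)-1-hydroxyethyl]-2,3-dihydro-1-benzofuran-3-ol; 20 isovaleryl chloride (3-methylbutanoyl chloride)
Product: 21 (1R)-1-[(2R,3R)-2-{3-[(tert-butyldimethylsilyl)oxy]prop-1-en-2-yl}-3-(3-methylbutanoyloxy)-2,3-dihydro-1-benzofuran-5-yl]ethyl 3-methylbutanoate
Conditions: 20 (3 equiv), pyridine (6 equiv), DMAP (0.2 equiv), CH2Cl2, 0 °C to rt
Reagents that add atoms: none
Why: DMAP-catalysed acylation (nucleophilic catalysis through the acylpyridinium ion) of both secondary alcohols with retention, since only O–H bonds are broken; the weak base and low temperature guard against elimination of the C3 ester towards the aromatic benzofuran.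

Step 12
Reactants: 21 (1R)-1-[(2R,3R)-2-{3-[(tert-butyldimethylsilyl)oxy]prop-1-en-2-yl}-3-(3-methylbutanoyloxy)-2,3-dihydro-1-benzofuran-5-yl]ethyl 3-methylbutanoate
Product: 22 (1R)-1-[(2R,3R)-2-(3-hydroxyprop-1-en-2-yl)-3-(3-methylbutanoyloxy)-2,3-dihydro-1-benzofuran-5-yl]ethyl 3-methylbutanoate
Conditions: HF·pyridine, excess pyridine, THF, 0 °C to rt
Reagents that add atoms: none
Why: Fluoride-mediated desilylation of a primary TBS ether with pyridine-buffered HF·pyridine, a medium too weakly acidic to ionise the two benzylic esters and not basic enough to cause acyl migration or elimination.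

Step 13
Reactants: 22 (1R)-1-[(2R,3R)-2-(3-hydroxyprop-1-en-2-yl)-3-(3-methylbutanoyloxy)-2,3-dihydro-1-benzofuran-5-yl]ethyl 3-methylbutanoate
Product: 23 (1R)-1-[(2R,3R)-3-(3-methylbutanoyloxy)-2-(3-oxoprop-1-en-2-yl)-2,3-dihydro-1-benzofuran-5-yl]ethyl 3-methylbutanoate (CNP0316116.1)
Conditions: Dess–Martin periodinane (1.3 equiv), NaHCO3 (5 equiv), CH2Cl2, 0 °C to rt
Reagents that add atoms: none
Why: Dess–Martin oxidation of a primary allylic alcohol to the α-substituted acrolein under bicarbonate buffer, mild and non-basic enough to leave the C2 stereocentre and the C3 ester untouched.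

**Compound list**

1 | 4'-hydroxyacetophenone | CC(=O)c1ccc(O)cc1 | starting material
2 | formaldehyde (used as paraformaldehyde) | C=O | starting material
3 | 1-[4-hydroxy-3-(hydroxymethyl)phenyl]ethanone (magnesium salt in the flask) | CC(=O)c1ccc(O)c(CO)c1 | intermediate
4 | 5-acetyl-2-hydroxybenzaldehyde | CC(=O)c1ccc(O)c(C=O)c1 | intermediate
5 | 5-acetyl-2-[(4-methoxybenzyl)oxy]benzaldehyde | CC(=O)c1ccc(OCc2ccc(OC)cc2)c(C=O)c1 | intermediate
6 | trimethylsilylacetylene | C#C[Si](C)(C)C | starting material
7 | 1-{3-[(1R)-1-hydroxy-3-(trimethylsilyl)prop-2-yn-1-yl]-4-[(4-methoxybenzyl)oxy]phenyl}ethanone | CC(=O)c1ccc(OCc2ccc(OC)cc2)c([C@H](C#C[Si](C)(C)C)O)c1 | intermediate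
8 | 1-{3-[(1S)-1-hydroxyprop-2-yn-1-yl]-4-[(4-methoxybenzyl)oxy]phenyl}ethanone | CC(=O)c1ccc(OCc2ccc(OC)cc2)c([C@H](C#C)O)c1 | intermediate
9 | 1-{3-[(1S)-4-(dicyclohexylamino)-1-hydroxybut-2-yn-1-yl]-4-[(4-methoxybenzyl)oxy]phenyl}ethanone | CC(=O)c1ccc(OCc2ccc(OC)cc2)c([C@H](C#CCN(C2CCCCC2)C2CCCCC2)O)c1 | intermediate
10 | 1-{3-[(1S)-1-hydroxybuta-2,3-dien-1-yl]-4-[(4-methoxybenzyl)oxy]phenyl}ethanone | CC(=O)c1ccc(OCc2ccc(OC)cc2)c([C@H](C=C=C)O)c1 | intermediate
11 | 1-{4-hydroxy-3-[(1S)-1-hydroxybuta-2,3-dien-1-yl]phenyl}ethanone | CC(=O)c1ccc(O)c([C@H](C=C=C)O)c1 | intermediate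
12 | carbon monoxide | [C-]#[O+] | starting material
13 | 2,3-cis σ-vinylpalladium chloride: 5-acetyl-2-[1-(chloropalladio)ethenyl]-2,3-dihydro-1-benzofuran-3-ol (other ligands on palladium omitted) | C=C([Pd]Cl)[C@H]1Oc2ccc(C(C)=O)cc2[C@H]1O | intermediate
14 | 2,3-cis acylpalladium chloride: 2-(5-acetyl-3-hydroxy-2,3-dihydro-1-benzofuran-2-yl)prop-2-enoylpalladium chloride (other ligands omitted) | C=C(C(=O)[Pd]Cl)[C@H]1Oc2ccc(C(C)=O)cc2[C@H]1O | intermediate
15 | (3aR,8bR)-7-acetyl-3-methylidene-3a,8b-dihydrofuro[3,2-b][1]benzofuran-2(3H)-one | C=C1[C@H]2Oc3ccc(C(C)=O)cc3[C@H]2OC1=O | intermediate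
16 | (3aR,8bR)-7-[(1R)-1-hydroxyethyl]-3-methylidene-3a,8b-dihydrofuro[3,2-b][1]benzofuran-2(3H)-one | C=C1[C@H]2Oc3ccc([C@@H](C)O)cc3[C@H]2OC1=O | intermediate
17 | (3aR,8bR)-7-[(1R)-1-hydroxyethyl]-3-methylidene-2,3,3a,8b-tetrahydrofuro[3,2-b][1]benzofuran-2-ol (lactol, anomeric centre undefined; aluminium salt in the flask) | C=C1[C@H]2Oc3ccc([C@@H](C)O)cc3[C@H]2OC1O | intermediate
18 | (2R,3R)-5-[(1R)-1-hydroxyethyl]-2-(3-hydroxyprop-1-en-2-yl)-2,3-dihydro-1-benzofuran-3-ol | C=C(CO)[C@H]1Oc2ccc([C@@H](C)O)cc2[C@H]1O | intermediate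
19 | (2R,3R)-2-{3-[(tert-butyldimethylsilyl)oxy]prop-1-en-2-yl}-5-[(1R)-1-hydroxyethyl]-2,3-dihydro-1-benzofuran-3-ol | C=C(CO[Si](C)(C)C(C)(C)C)[C@H]1Oc2ccc([C@@H](C)O)cc2[C@H]1O | intermediate
20 | isovaleryl chloride (3-methylbutanoyl chloride) | CC(C)CC(Cl)=O | starting material
21 | (1R)-1-[(2R,3R)-2-{3-[(tert-butyldimethylsilyl)oxy]prop-1-en-2-yl}-3-(3-methylbutanoyloxy)-2,3-dihydro-1-benzofuran-5-yl]ethyl 3-methylbutanoate | C=C(CO[Si](C)(C)C(C)(C)C)[C@H]1Oc2ccc([C@@H](C)OC(=O)CC(C)C)cc2[C@H]1OC(=O)CC(C)C | intermediate
22 | (1R)-1-[(2R,3R)-2-(3-hydroxyprop-1-en-2-yl)-3-(3-methylbutanoyloxy)-2,3-dihydro-1-benzofuran-5-yl]ethyl 3-methylbutanoate | C=C(CO)[C@H]1Oc2ccc([C@@H](C)OC(=O)CC(C)C)cc2[C@H]1OC(=O)CC(C)C | intermediate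
23 | (1R)-1-[(2R,3R)-3-(3-methylbutanoyloxy)-2-(3-oxoprop-1-en-2-yl)-2,3-dihydro-1-benzofuran-5-yl]ethyl 3-methylbutanoate (CNP0316116.1) | C=C(C=O)[C@H]1Oc2ccc([C@@H](C)OC(=O)CC(C)C)cc2[C@H]1OC(=O)CC(C)C | target

**Count and risks**

Total: 13 steps. Longest linear sequence: 13 steps (1 to 23); compounds 2, 6, 12 and 20 are bought.

Steps most likely to fail:

Step 7 (proposed method). What may go wrong: the carbinol hydroxyl attacks the allene terminus first in a 5-endo mode, and after carbonylation the phenol traps the acylpalladium to give an isomeric lactone; or the trans series forms irreversibly and the catalyst stalls as palladium metal. The fallback uses known chemistry, sets out from 11 and comes back at 15. Iodocyclisation of 11 with N-iodosuccinimide and NaHCO3 in MeCN at 0 °C is an electrophilic haloetherification of an allenyl alcohol, with iodine going to the central allene carbon and the phenol oxygen to the proximal one. It should give the 2-(1-iodoethenyl)-2,3-dihydrobenzofuran-3-ol, whose 2,3-cis isomer is 1-[(2S,3R)-3-hydroxy-2-(1-iodoethenyl)-2,3-dihydro-1-benzofuran-5-yl]ethanone F1. Cyclocarbonylation of F1 with Pd(PPh3)4 (5 mol%), CO (1 atm) and K2CO3 in MeCN at 60 °C (oxidative addition of zerovalent palladium into the vinyl iodide, CO insertion, lactonisation by the cis hydroxyl) should then give 15. The trans iodide cannot lactonise and is removed by chromatography at either stage.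

Step 5. What may go wrong: base-induced isomerisation of the aryl propargylic carbinol to an enone at 100 °C, or Mannich or aldol reaction of the acetyl group with formaldehyde. The fallback sets out from 5 and comes back at 10, replacing steps 3 to 5. Aldehyde 5 is alkynylated under the conditions of step 3 with methyl prop-2-yn-1-yl carbonate in place of 6 to give (4S)-4-{5-acetyl-2-[(4-methoxybenzyl)oxy]phenyl}-4-hydroxybut-2-yn-1-yl methyl carbonate F2. Palladium-catalysed formate hydrogenolysis of this primary propargylic carbonate (Pd2(dba)3, n-Bu3P, HCO2NH4, THF, rt; Tsuji conditions for 2-alkynyl carbonates) delivers hydride through the allenylpalladium hydride to the alkyne carbon next to the carbinol. This should give 10 at room temperature without formaldehyde or amine.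

Step 3. What may go wrong: zinc enolate formation at the acetyl group followed by aldol oligomerisation under the ProPhenol conditions, or insufficient facial selectivity with the ortho-alkoxy aldehyde. The fallback sets out from 5 and comes back at 7. Chemoselective addition of Me3SiC≡CMgBr to the aldehyde of 5 in THF at −78 °C gives racemic 1-{3-[1-hydroxy-3-(trimethylsilyl)prop-2-yn-1-yl]-4-[(4-methoxybenzyl)oxy]phenyl}ethanone F3. Oxidation with MnO2 in CH2Cl2 gives the ynone 1-{5-acetyl-2-[(4-methoxybenzyl)oxy]phenyl}-3-(trimethylsilyl)prop-2-yn-1-one F4. Midland reduction of F4 with (R)-Alpine-borane (concentrated THF, rt) reduces alkynyl ketones but not aryl methyl ketones, and should give 7 with the aryl group acting as the large substituent, by analogy with the (R)-1-alkyn-3-ols obtained from alkyl alkynyl ketones.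

**Further compounds**

F1 | step 7 | 1-[(2S,3R)-3-hydroxy-2-(1-iodoethenyl)-2,3-dihydro-1-benzofuran-5-yl]ethanone | IC(=C)[C@H]1Oc2ccc(C(C)=O)cc2[C@H]1O
F2 | step 5 | (4S)-4-{5-acetyl-2-[(4-methoxybenzyl)oxy]phenyl}-4-hydroxybut-2-yn-1-yl methyl carbonate | CC(=O)c1ccc(OCc2ccc(OC)cc2)c([C@H](C#CCOC(=O)OC)O)c1
F3 | step 3 | racemic 1-{3-[1-hydroxy-3-(trimethylsilyl)prop-2-yn-1-yl]-4-[(4-methoxybenzyl)oxy]phenyl}ethanone | CC(=O)c1ccc(OCc2ccc(OC)cc2)c(C(O)C#C[Si](C)(C)C)c1
F4 | step 3 | 1-{5-acetyl-2-[(4-methoxybenzyl)oxy]phenyl}-3-(trimethylsilyl)prop-2-yn-1-one | CC(=O)c1ccc(OCc2ccc(OC)cc2)c(C(=O)C#C[Si](C)(C)C)c1
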